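**Plan**
- Retrosynthesis cuts the two aryl–CH2 bonds of the prenyl groups, C8–C1'' on ring A and C2'–C1''' on ring B. Each is traced back to an allyl ether on a phenolic oxygen (O5–prenyl, O3'–1,1-dimethylallyl), and these O–C bonds and an O7 acetal lead back to (S)-hesperetin.
- The feature that allows this: C8 is para to O5 and reachable through C6, the only free ortho carbon of O5. C2' is the only free carbon ortho to O3', because C4' carries the methoxy group. Both prenyl groups can therefore be passed from oxygen to carbon by [3,3] shifts on the intact chromanone and ring B.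
- Forward: no ring is made. O7 is capped, O3' is tert-prenylated, O5 is prenylated, both allyl groups migrate to carbon in one operation, and O7 is freed.
- Stereochemistry: the only stereocentre, C2 (S), is bought with hesperetin. Every later step is neutral or mildly acidic so that the flavanone does not open to the chalcone.

Key step: step 5

Assumption: (S)-hesperetin is taken as purchasable as the single enantiomer (ee checked by chiral HPLC before use); in step 5 the chelation-assisted ring-A shift is taken to run ahead of the ring-B shift, an order that does not change the product.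

Step 1
Reactants: 1 (2S)-hesperetin
Product: 2 (2S)-7-O-MOM-hesperetin
Conditions: MOMCl (1.05 equiv), i-Pr2NEt (1.1 equiv), THF, 0 °C
Reagents that add atoms: chloromethyl methyl ether, COCCl
Why: The 7-OH, para to the C4 carbonyl, is the most acidic phenol (the 5-OH is tied up in a hydrogen bond to C4=O and the 3'-OH is an ordinary guaiacol-type phenol), so one equivalent of MOMCl with a hindered amine should O-alkylate O7 selectively (Williamson-type etherification) at a temperature where C2 is not endangered.

Step 2
Reactants: 3 2-methylbut-3-en-2-ol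
Product: 5 methyl 2-methylbut-3-en-2-yl carbonate, via lithium 2-methylbut-3-en-2-olate 4 (not isolated)
Conditions: n-BuLi, THF, −78 °C; ClCO2Me, −78 °C → rt
Reagents that add atoms: methyl chloroformate, COC(=O)Cl
Why: Acylation of the lithium alkoxide of a tertiary allylic alcohol with a chloroformate is the standard way to tertiary allyl carbonates for Tsuji–Trost chemistry.

Step 3
Reactants: 2 (2S)-7-O-MOM-hesperetin; 5 methyl 2-methylbut-3-en-2-yl carbonate
Product: 6 (2S)-7-O-MOM-3'-O-(1,1-dimethylallyl)hesperetin
Conditions: 5 (1.5 equiv), Pd(PPh3)4 (5 mol %), THF, 0 °C → rt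
Reagents that add atoms: none
Why: In this Tsuji–Trost O-allylation Pd(0) ionises the carbonate with loss of CO2, the methoxide released deprotonates the free 3'-phenol, and the phenoxide attacks the more substituted terminus of the 1,1-dimethyl-π-allyl complex under kinetic control to give the tertiary ether, while the hydrogen-bonded 5-OH should stay out.

Step 4
Reactants: 6 (2S)-7-O-MOM-3'-O-(1,1-dimethylallyl)hesperetin; 7 3-methylbut-2-en-1-ol
Product: 8 (2S)-7-O-MOM-5-O-prenyl-3'-O-(1,1-dimethylallyl)hesperetin
Conditions: 7 (1.5 equiv), PPh3, DIAD, THF, 0 °C → rt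
Reagents that add atoms: none
Why: Mitsunobu etherification is the established neutral method for alkylating the chelated 5-OH of flavanones with prenyl alcohol, the 5-OH is the only acidic site left, and neither the tertiary allyl ether nor C2 is touched.

Step 5
Reactants: 8 (2S)-7-O-MOM-5-O-prenyl-3'-O-(1,1-dimethylallyl)hesperetin
Product: 13 (2S)-7-O-MOM-8,2'-diprenylhesperetin, via C6 reverse-prenyl dienone 9 (not isolated), via C8 prenyl dienone 10 (not isolated), via 8-prenyl 3'-O-tert-prenyl ether 11 (not isolated), via ring-B ortho-dienone 12 (not isolated)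
Conditions: Eu(fod)3 (10 mol %), NaHCO3, PhCl, 85 °C then 120 °C
Reagents that add atoms: none
Why: Eu(III) chelates C4=O and O5 and so accelerates the aromatic Claisen [3,3] shift of the prenyl group from O5 to C6, the only free ortho carbon (C4a is the ring fusion), to give dienone 9 with a crowded 1,1-dimethylallyl group; a Cope [3,3] shift then hands the group on to C8, para to O5, with a second allyl inversion that restores the normal prenyl connectivity (dienone 10), and enolisation gives the chelated phenol 11. The tertiary allyl ether on O3' undergoes an ortho-Claisen [3,3] shift through a chair transition state to C2' (dienone 12), the single allyl inversion turning the 1,1-dimethylallyl ether into a C-prenyl group, and tautomerisation gives 13. The closest known reactions are the europium(III)-catalysed para-Claisen–Cope rearrangement of 5-O-prenylflavanones to 8-prenylflavanones and the ortho-Claisen rearrangement of aryl 1,1-dimethylallyl ethers of guaiacol type, here run in one flask. No ring closes and no stereocentre is created: C2 takes no part, and the neutral, bicarbonate-buffered medium is chosen so that the flavanone does not open to the chalcone. The step needs C8 over C6 on ring A, which rests on the strain of the quaternary allyl group at C6 between C5=O and the C7 OMOM group pushing the Cope shift ahead of enolisation, and C2' over C4' and C6' on ring B, which rests on the methoxy group blocking C4' and on the tertiary allyl terminus being unable to reach the para carbon C6' without building a quaternary centre.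

Step 6
Reactants: 13 (2S)-7-O-MOM-8,2'-diprenylhesperetin
Product: 14 (2S)-8,2'-diprenylhesperetin (CNP0115880.1)
Conditions: 3 M aq HCl, MeOH, rt → 40 °C, stopped at full conversion
Reagents that add atoms: none
Why: Acid-catalysed acetal exchange with methanol cleaves the aryl MOM ether under conditions mild and short enough that prenyl groups ortho to phenols and the C2 centre of a 5-hydroxyflavanone should persist.

**Compound list**
1 | (2S)-hesperetin, (2S)-5,7-dihydroxy-2-(3-hydroxy-4-methoxyphenyl)chroman-4-one | COc1ccc([C@@H]2CC(=O)c3c(O)cc(O)cc3O2)cc1O | starting material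
2 | (2S)-7-O-MOM-hesperetin, (2S)-5-hydroxy-2-(3-hydroxy-4-methoxyphenyl)-7-(methoxymethoxy)chroman-4-one | COc1ccc([C@@H]2CC(=O)c3c(O)cc(OCOC)cc3O2)cc1O | intermediate
3 | 2-methylbut-3-en-2-ol | C=CC(C)(C)O | starting material
4 | lithium 2-methylbut-3-en-2-olate (not isolated) | C=CC(C)(C)[O-].[Li+] | intermediate
5 | methyl 2-methylbut-3-en-2-yl carbonate | C=CC(C)(C)OC(=O)OC | intermediate
6 | (2S)-7-O-MOM-3'-O-(1,1-dimethylallyl)hesperetin, (2S)-5-hydroxy-7-(methoxymethoxy)-2-[4-methoxy-3-(2-methylbut-3-en-2-yloxy)phenyl]chroman-4-one | COc1ccc([C@@H]2CC(=O)c3c(O)cc(OCOC)cc3O2)cc1OC(C)(C)C=C | intermediate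
7 | 3-methylbut-2-en-1-ol (prenyl alcohol) | CC(C)=CCO | starting material
8 | (2S)-7-O-MOM-5-O-prenyl-3'-O-(1,1-dimethylallyl)hesperetin, (2S)-7-(methoxymethoxy)-2-[4-methoxy-3-(2-methylbut-3-en-2-yloxy)phenyl]-5-(3-methylbut-2-enyloxy)chroman-4-one | COc1ccc([C@@H]2CC(=O)c3c(OCC=C(C)C)cc(OCOC)cc3O2)cc1OC(C)(C)C=C | intermediate
9 | C6 dienone (not isolated): (2S)-7-(methoxymethoxy)-6-(2-methylbut-3-en-2-yl)-2-[4-methoxy-3-(2-methylbut-3-en-2-yloxy)phenyl]-2,3-dihydrochromene-4,5(6H)-dione, both C6 epimers | COc1ccc([C@@H]2CC(=O)C3=C(O2)C=C(OCOC)C(C(C)(C)C=C)C3=O)cc1OC(C)(C)C=C | intermediate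
10 | C8 dienone (not isolated): (2S)-7-(methoxymethoxy)-8-(3-methylbut-2-enyl)-2-[4-methoxy-3-(2-methylbut-3-en-2-yloxy)phenyl]-2,3-dihydrochromene-4,5(8H)-dione, both C8 epimers | COc1ccc([C@@H]2CC(=O)C3=C(O2)C(CC=C(C)C)C(OCOC)=CC3=O)cc1OC(C)(C)C=C | intermediate
11 | (2S)-5-hydroxy-7-(methoxymethoxy)-8-(3-methylbut-2-enyl)-2-[4-methoxy-3-(2-methylbut-3-en-2-yloxy)phenyl]chroman-4-one (not isolated) | COc1ccc([C@@H]2CC(=O)c3c(O)cc(OCOC)c(CC=C(C)C)c3O2)cc1OC(C)(C)C=C | intermediate
12 | ring-B ortho-dienone (not isolated): 5-[(2S)-5-hydroxy-7-(methoxymethoxy)-8-(3-methylbut-2-enyl)-4-oxochroman-2-yl]-2-methoxy-6-(3-methylbut-2-enyl)cyclohexa-2,4-dien-1-one, both epimers at the sp3 ring carbon | COC1=CC=C([C@@H]2CC(=O)c3c(O)cc(OCOC)c(CC=C(C)C)c3O2)C(CC=C(C)C)C1=O | intermediate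
13 | (2S)-7-O-MOM-8,2'-diprenylhesperetin, (2S)-5-hydroxy-2-[3-hydroxy-4-methoxy-2-(3-methylbut-2-enyl)phenyl]-7-(methoxymethoxy)-8-(3-methylbut-2-enyl)chroman-4-one | COc1ccc([C@@H]2CC(=O)c3c(O)cc(OCOC)c(CC=C(C)C)c3O2)c(CC=C(C)C)c1O | intermediate
14 | (2S)-5,7-dihydroxy-2-[3-hydroxy-4-methoxy-2-(3-methylbut-2-enyl)phenyl]-8-(3-methylbut-2-enyl)chroman-4-one (CNP0115880.1) | COc1ccc([C@@H]2CC(=O)c3c(O)cc(O)c(CC=C(C)C)c3O2)c(CC=C(C)C)c1O | target

**Step count**
Total steps: 6. Longest linear sequence: 5 (steps 1, 3, 4, 5, 6 from 1); step 2 is a one-step side branch.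

**Steps most likely to fail**

1. Step 5. The Lewis acid may ionise the tertiary aryl allyl ether, so that the C5 unit is lost or re-attached unselectively. The C6 dienone may also enolise before the Cope shift, and C2 may erode slowly through reversible ring opening at the higher temperature. The fallback separates the two sigmatropic events so that europium never meets the tertiary ether. It sets out from 6 and returns at 14. Heating 6 without any Lewis acid (PhMe, 120 °C, sealed tube) should effect only the ring-B ortho-Claisen rearrangement and give (2S)-7-O-MOM-2'-prenylhesperetin F1. The new 3'-OH is capped with MOMCl/i-Pr2NEt to give (2S)-7,3'-di-O-MOM-2'-prenylhesperetin F2. Mitsunobu reaction with 7 (PPh3, DIAD, THF) gives (2S)-7,3'-di-O-MOM-5-O-prenyl-2'-prenylhesperetin F3. The Eu(fod)3-catalysed Claisen–Cope rearrangement (NaHCO3, PhCl, 85 °C) then gives (2S)-7,3'-di-O-MOM-8,2'-diprenylhesperetin F4, and methanolic HCl removes both acetals to give 14.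

2. Step 3. Palladium may re-ionise the tertiary ether so that it drifts to the linear prenyl ether, or the ring-A phenoxide may be allylated at O5 or at C6/C8. The fallback builds the tertiary ether without a π-allyl intermediate. It sets out from 2 and returns at 6. Copper-catalysed propargylation of the 3'-phenol (3-chloro-3-methylbut-1-yne, CuCl2 cat., DBU, MeCN, 0 °C, ee checked afterwards) gives (2S)-7-O-MOM-3'-O-(1,1-dimethylpropargyl)hesperetin F5. Lindlar semi-hydrogenation (H2, Pd/CaCO3–Pb, quinoline, EtOAc) then gives 6.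

3. Step 1. Site control may be lost, with alkylation at O3' as well as, or instead of, O7. The fallback differentiates the phenols by acyl chemistry and sets out from 1, returning at 2. Ac2O/pyridine acetylates the two non-chelated phenols to give (2S)-7,3'-di-O-acetylhesperetin F6. The most labile 7-O-acetyl group is removed selectively with PhSH/imidazole in NMP to give (2S)-3'-O-acetylhesperetin F7. MOMCl/i-Pr2NEt then gives (2S)-3'-O-acetyl-7-O-MOM-hesperetin F8, and brief methanolysis (cat. K2CO3, MeOH, 0 °C) gives 2.

**Further compounds**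
F1 | step 5 | (2S)-7-O-MOM-2'-prenylhesperetin | COc1ccc([C@@H]2CC(=O)c3c(O)cc(OCOC)cc3O2)c(CC=C(C)C)c1O
F2 | step 5 | (2S)-7,3'-di-O-MOM-2'-prenylhesperetin | COCOc1c(OC)ccc([C@@H]2CC(=O)c3c(O)cc(OCOC)cc3O2)c1CC=C(C)C
F3 | step 5 | (2S)-7,3'-di-O-MOM-5-O-prenyl-2'-prenylhesperetin | COCOc1c(OC)ccc([C@@H]2CC(=O)c3c(OCC=C(C)C)cc(OCOC)cc3O2)c1CC=C(C)C
F4 | step 5 | (2S)-7,3'-di-O-MOM-8,2'-diprenylhesperetin | COCOc1c(OC)ccc([C@@H]2CC(=O)c3c(O)cc(OCOC)c(CC=C(C)C)c3O2)c1CC=C(C)C
F5 | step 3 | (2S)-7-O-MOM-3'-O-(1,1-dimethylpropargyl)hesperetin | COc1ccc([C@@H]2CC(=O)c3c(O)cc(OCOC)cc3O2)cc1OC(C)(C)C#C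
F6 | step 1 | (2S)-7,3'-di-O-acetylhesperetin | COc1ccc([C@@H]2CC(=O)c3c(O)cc(OC(C)=O)cc3O2)cc1OC(C)=O
F7 | step 1 | (2S)-3'-O-acetylhesperetin | COc1ccc([C@@H]2CC(=O)c3c(O)cc(O)cc3O2)cc1OC(C)=O
F8 | step 1 | (2S)-3'-O-acetyl-7-O-MOM-hesperetin | COc1ccc([C@@H]2CC(=O)c3c(O)cc(OCOC)cc3O2)cc1OC(C)=O
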